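**Retrosynthetic overview**
1. Target ⇒ 7,3',4'-tri-O-benzyl-(−)-epicatechin with free 3-OH and 5-OH, plus two tri-O-benzylgallic acids. The forward steps are a double esterification and removal of nine O-benzyl groups by hydrogenolysis.
2. cis-(2R,3R)-diol ⇒ racemic 5-hydroxyflavan-3-one that epimerises at C2. Asymmetric transfer hydrogenation with dynamic kinetic resolution sets C2 and C3 in one operation.
3. Flavan-3-one ⇒ 3-nitro-2H-chromene, with NO2 as a masked C=O (reductive Nef).
4. Key disconnection C3–C4, together with O1–C2. C3 reacts as a nitronate (a masked acyl anion) and attacks the aldehyde carbon C4. This happens in an oxa-Michael/Henry/dehydration domino between mirror-symmetric 4-O-benzylphloroglucinaldehyde and 3,4-dibenzyloxy-β-nitrostyrene.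
5. Ring order: rings A and B are bought and ring C closes in the domino step. The ortho-OH that is not used becomes the free 5-OH, so 5-O and 7-O are told apart without extra protecting-group steps.

Assumption: the SMILES is read as (2R,3R), the (−)-epicatechin series, and 1, 3 and 11 are bought as catalogue compounds.

**Step 1**
Reactants: 1 2,4,6-trihydroxybenzaldehyde
Product: 2 4-(benzyloxy)-2,6-dihydroxybenzaldehyde
Conditions: BnBr (1.0 equiv), CsHCO3 (1.2 equiv), MeCN, 60 °C
Reagents that add atoms: benzyl bromide, BrCc1ccccc1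
Why: Williamson ether synthesis in which the 4-OH, the most acidic phenol (para to CHO) and the one not hydrogen-bonded to or shielded by the aldehyde, is the only one ionised by the weak base, so one equivalent of BnBr alkylates it and ring A stays symmetric.

**Step 2**
Reactants: 2 4-(benzyloxy)-2,6-dihydroxybenzaldehyde; 3 (E)-3,4-bis(benzyloxy)-β-nitrostyrene
Product: 6 rac-2-[3,4-bis(benzyloxy)phenyl]-7-(benzyloxy)-3-nitro-2H-chromen-5-ol, via nitronate adduct 4 (not isolated), via nitroaldol 5 (not isolated)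
Conditions: DABCO (0.5 equiv), 4 Å MS, MeCN, 60 °C
Reagents that add atoms: none
Why: Domino oxa-Michael/Henry (nitroaldol)/dehydration in which a phenoxide of 2 adds to the β-carbon of 3 and turns C3 into a nitronate, a masked acyl anion (NO2 becomes C=O in step 3), which attacks the aldehyde carbon C4 intramolecularly so that two carbonyl-level, normally electrophilic carbons are joined; loss of water makes the sequence irreversible, either of the two equivalent ortho-OH groups closes ring C and leaves the other as the free 5-OH, and C2 is deliberately formed racemic because it is set in step 4.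

**Step 3**
Reactants: 6 rac-2-[3,4-bis(benzyloxy)phenyl]-7-(benzyloxy)-3-nitro-2H-chromen-5-ol
Product: 8 rac-2-[3,4-bis(benzyloxy)phenyl]-7-(benzyloxy)-5-hydroxychroman-3-one, via ketimine 7 (not isolated)
Conditions: Fe powder (6 equiv), AcOH/H2O (9:1), 80 °C, N2
Reagents that add atoms: water, O
Why: Reductive Nef-type unmasking, known for 3-nitro-2H-chromenes and β-alkyl-β-nitrostyrenes, in which iron in acetic acid reduces the conjugated nitroalkene through the oxime to the ketimine, which is hydrolysed in the aqueous acid faster than it is reduced further, while benzyl ethers and the phenol are inert.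

**Step 4**
Reactants: 8 rac-2-[3,4-bis(benzyloxy)phenyl]-7-(benzyloxy)-5-hydroxychroman-3-one
Product: 10 (2R,3R)-2-[3,4-bis(benzyloxy)phenyl]-7-(benzyloxy)chromane-3,5-diol, via achiral enol 9 (not isolated)
Conditions: RuCl[(R,R)-TsDPEN](p-cymene) (2 mol %), HCO2H/Et3N (1:1), CH2Cl2, 35 °C, Ar
Reagents that add atoms: none
Why: Proposed new method: Noyori–Ikariya asymmetric transfer hydrogenation under dynamic kinetic resolution, whose closest known relatives are the ATH–DKR of 1-aryl-2-tetralones to cis-alcohols and of benzoin; C2–H (α to C=O, benzylic and α-oxygenated) is exchanged by Et3N through enol 9 faster than this non-conjugated ketone is reduced, the bulky Ru–H adds anti to the 2-aryl group (hence cis), and with the aryl- and oxygen-bearing C2 flank taking the place of the aryl group in the CH/π model the (R,R)-catalyst is predicted to consume the (2R)-ketone and give (3R), so both stereocentres are set together.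

**Step 5**
Reactants: 10 (2R,3R)-2-[3,4-bis(benzyloxy)phenyl]-7-(benzyloxy)chromane-3,5-diol; 11 3,4,5-tris(benzyloxy)benzoic acid (2.4 equiv)
Product: 13 (2R,3R)-2-[3,4-bis(benzyloxy)phenyl]-7-(benzyloxy)chromane-3,5-diyl bis[3,4,5-tris(benzyloxy)benzoate], via O-acylisourea 12 (not isolated)
Conditions: DCC (2.6 equiv), DMAP (0.4 equiv), CH2Cl2, 0 °C to rt
Reagents that add atoms: none
Why: Steglich esterification that acylates the only two free hydroxyls (phenolic 5-OH and axial 3-OH) in one operation, and neither C–O bond at a stereocentre is broken, so C2 and C3 are untouched.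

**Step 6**
Reactants: 13 (2R,3R)-2-[3,4-bis(benzyloxy)phenyl]-7-(benzyloxy)chromane-3,5-diyl bis[3,4,5-tris(benzyloxy)benzoate]
Product: 14 (−)-epicatechin 3,5-di-O-gallate
Conditions: H2 (1 atm), Pd(OH)2/C (20 wt %), THF/EtOAc (1:1), rt
Reagents that add atoms: none
Why: Global catalytic hydrogenolysis of the nine O-benzyl ethers under neutral, alcohol-free conditions, which spares both gallate esters (including the labile aryl ester at O-5) and the cyclic C2–O1 bond and leaves the stereocentres unchanged.

**Compound list**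
1 | 2,4,6-trihydroxybenzaldehyde | O=Cc1c(O)cc(O)cc1O | starting material
2 | 4-(benzyloxy)-2,6-dihydroxybenzaldehyde | O=Cc1c(O)cc(OCc2ccccc2)cc1O | intermediate
3 | (E)-3,4-bis(benzyloxy)-β-nitrostyrene | O=[N+]([O-])/C=C/c1ccc(OCc2ccccc2)c(OCc2ccccc2)c1 | starting material
4 | rac-4-(benzyloxy)-2-{1-[3,4-bis(benzyloxy)phenyl]-2-nitroethoxy}-6-hydroxybenzaldehyde (drawn neutral; reacts as its C3 nitronate) | O=Cc1c(O)cc(OCc2ccccc2)cc1OC(C[N+](=O)[O-])c1ccc(OCc2ccccc2)c(OCc2ccccc2)c1 | intermediate
5 | 2-[3,4-bis(benzyloxy)phenyl]-7-(benzyloxy)-3-nitrochromane-4,5-diol (racemic mixture of diastereomers) | OC1c2c(O)cc(OCc3ccccc3)cc2OC(c2ccc(OCc3ccccc3)c(OCc3ccccc3)c2)C1[N+](=O)[O-] | intermediate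
6 | rac-2-[3,4-bis(benzyloxy)phenyl]-7-(benzyloxy)-3-nitro-2H-chromen-5-ol | O=[N+]([O-])C1=Cc2c(O)cc(OCc3ccccc3)cc2OC1c1ccc(OCc2ccccc2)c(OCc2ccccc2)c1 | intermediate
7 | rac-2-[3,4-bis(benzyloxy)phenyl]-7-(benzyloxy)-3-iminochroman-5-ol | N=C1Cc2c(O)cc(OCc3ccccc3)cc2OC1c1ccc(OCc2ccccc2)c(OCc2ccccc2)c1 | intermediate
8 | rac-2-[3,4-bis(benzyloxy)phenyl]-7-(benzyloxy)-5-hydroxychroman-3-one | O=C1Cc2c(O)cc(OCc3ccccc3)cc2OC1c1ccc(OCc2ccccc2)c(OCc2ccccc2)c1 | intermediate
9 | 2-[3,4-bis(benzyloxy)phenyl]-7-(benzyloxy)-4H-chromene-3,5-diol (achiral C2=C3 enol) | OC1=C(c2ccc(OCc3ccccc3)c(OCc3ccccc3)c2)Oc2cc(OCc3ccccc3)cc(O)c2C1 | intermediate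
10 | (2R,3R)-2-[3,4-bis(benzyloxy)phenyl]-7-(benzyloxy)chromane-3,5-diol (7,3',4'-tri-O-benzyl-(−)-epicatechin) | Oc1cc(OCc3ccccc3)cc2c1C[C@@H](O)[C@@H](c1ccc(OCc3ccccc3)c(OCc3ccccc3)c1)O2 | intermediate
11 | 3,4,5-tris(benzyloxy)benzoic acid | OC(=O)c1cc(OCc2ccccc2)c(OCc2ccccc2)c(OCc2ccccc2)c1 | starting material
12 | N,N'-dicyclohexyl-O-[3,4,5-tris(benzyloxy)benzoyl]isourea | O=C(OC(=NC1CCCCC1)NC1CCCCC1)c1cc(OCc2ccccc2)c(OCc2ccccc2)c(OCc2ccccc2)c1 | intermediate
13 | (2R,3R)-2-[3,4-bis(benzyloxy)phenyl]-7-(benzyloxy)chromane-3,5-diyl bis[3,4,5-tris(benzyloxy)benzoate] | O=C(Oc1cc(OCc3ccccc3)cc2c1C[C@@H](OC(=O)c1cc(OCc3ccccc3)c(OCc3ccccc3)c(OCc3ccccc3)c1)[C@@H](c1ccc(OCc3ccccc3)c(OCc3ccccc3)c1)O2)c1cc(OCc2ccccc2)c(OCc2ccccc2)c(OCc2ccccc2)c1 | intermediate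
14 | (−)-epicatechin 3,5-di-O-gallate, (2R,3R)-2-(3,4-dihydroxyphenyl)-7-hydroxychromane-3,5-diyl bis(3,4,5-trihydroxybenzoate) | O=C(Oc1cc(O)cc2c1C[C@@H](OC(=O)c1cc(O)c(O)c(O)c1)[C@@H](c1ccc(O)c(O)c1)O2)c1cc(O)c(O)c(O)c1 | target

**Totals**
Total step count: 6.
Longest linear sequence: 6 (1 → 2 → 6 → 8 → 10 → 13 → 14).

**Three steps most likely to fail**

**Step 4 (transfer hydrogenation with dynamic kinetic resolution).**
- The size and sense of catalyst control on a flavan-3-one are untested, and reduction could outrun C2 epimerisation.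
- The absolute configuration of 10 must be checked on the first run. The mirror-image catalyst is equally available.
- The fallback sets out from 8 and comes back at 10. LiBH(s-Bu)3 (2.2 equiv, THF, −78 °C) attacks anti to the 2-aryl group and gives only the cis-alcohol, as a racemate.
- That racemate is a 1:1 mixture of 10 and the (2S,3S)-2-[3,4-bis(benzyloxy)phenyl]-7-(benzyloxy)chromane-3,5-diol F3.
- The two are separated by preparative chiral SFC on an amylose tris(3,5-dimethylphenylcarbamate) phase. Stereocontrol then rests on substrate-controlled reduction plus resolution instead of catalyst control.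

**Step 2 (domino ring closure).**
- The aldehyde of 2 is a deactivated vinylogous acid and 3 is an electron-rich acceptor, so both the oxa-Michael equilibrium and the Henry closure may be sluggish.
- The fallback sets out from 2 and comes back at 6. It changes the electrophile at C4.
- 2 is condensed with p-toluenesulfonamide (Si(OEt)4, 120 °C) to the (E)-N-[4-(benzyloxy)-2,6-dihydroxybenzylidene]-4-methylbenzenesulfonamide F1.
- F1 is then combined with 3 (DABCO, toluene, 40 °C). The same nitronate now closes ring C by an aza-Henry addition to a far more electrophilic C=N carbon.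
- E1cB loss of the sulfonamide, a better leaving group than hydroxide, delivers 6.

**Step 3 (unmasking of the ketone).**
- Hot Fe/AcOH may over-reduce to the 3-amine or degrade the oxidation-prone ketone.
- The fallback sets out from 6 and comes back at 8. It separates the C=C reduction from the C–N cleavage.
- NaBH4 (THF/MeOH, 0 °C) adds hydride 1,4 to give the rac-2-[3,4-bis(benzyloxy)phenyl]-7-(benzyloxy)-3-nitrochroman-5-ol F2.
- The nitronate of F2 (NaOMe, MeOH) is run into buffered aqueous TiCl3/NH4OAc at 0 °C (McMurry variant of the Nef reaction) to give 8 under nearly neutral, cold conditions.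
- Any ring-opening and reclosure of the nitronate is harmless because the material is racemic at this stage.

**Further compounds**
F1 | step 2 | (E)-N-[4-(benzyloxy)-2,6-dihydroxybenzylidene]-4-methylbenzenesulfonamide | Cc1ccc(cc1)S(=O)(=O)/N=C/c1c(O)cc(OCc2ccccc2)cc1O
F2 | step 3 | rac-2-[3,4-bis(benzyloxy)phenyl]-7-(benzyloxy)-3-nitrochroman-5-ol (cis/trans mixture) | O=[N+]([O-])C1Cc2c(O)cc(OCc3ccccc3)cc2OC1c1ccc(OCc2ccccc2)c(OCc2ccccc2)c1
F3 | step 4 | (2S,3S)-2-[3,4-bis(benzyloxy)phenyl]-7-(benzyloxy)chromane-3,5-diol | Oc1cc(OCc3ccccc3)cc2c1C[C@H](O)[C@H](c1ccc(OCc3ccccc3)c(OCc3ccccc3)c1)O2
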